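**Strategy.** Ring B of the target carries O6 and the C9 hydroxyl on the same face, 1,4 to each other across C7=C8. The route therefore cuts both C–O bonds at once, back to a C6=C7–C8=C9 diene and O2. Photosensitised singlet oxygen adds across C6 and C9 of a cis-fused drima-6,8-dien-11-oate, closing a peroxide-bridged 2,3-dioxabicyclo[2.2.2]octene and setting both carbinol stereocentres in one operation, the folded ring A directing attack to the β-face. The precursor is the 2-(trimethylsilyl)ethyl dienoate with C12 still a methyl group, built from (S)-carvone. Afterwards only O–O reduction, C12 oxidation, O6 acylation and ester cleavage remain.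

Key step: step 9

Remark: the target SMILES specifies a cis ring fusion (H5 and the C10 methyl on the same face as O6 and the C9 hydroxyl) and the open γ-formyl acid form; both are taken as intended. Bicyclic compounds use drimane numbering (C11 on C9, C12 on C8), β is the face of ring B bearing the C10 methyl, and monocyclic intermediates keep carvone numbering.

Step 1
Reactants: 1 3-(trimethylsilyl)prop-2-yn-1-ol
Product: 2 (Z)-3-(trimethylsilyl)prop-2-en-1-ol
Conditions: H2 (1 atm), Ni(OAc)2·4H2O (cat.), NaBH4 (cat.), H2NCH2CH2NH2, EtOH, rt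
Reagents that add atoms: none
Why: Syn semihydrogenation of the silylalkyne on amine-poisoned nickel boride delivers both hydrogens to one face and should stop at the cis-vinylsilane, whose Z geometry is needed for the endocyclic ring closure in step 5.

Step 2
Reactants: 2 (Z)-3-(trimethylsilyl)prop-2-en-1-ol
Product: 3 (Z)-(3-bromoprop-1-en-1-yl)trimethylsilane
Conditions: CBr4, PPh3, CH2Cl2, 0 °C (used freshly prepared)
Reagents that add atoms: tetrabromomethane, BrC(Br)(Br)Br
Why: Appel bromination replaces the primary allylic hydroxyl by SN2 displacement of an oxyphosphonium group under neutral conditions that leave the Z-vinylsilane untouched.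

Step 3
Reactants: 4 (S)-carvone; 3 (Z)-(3-bromoprop-1-en-1-yl)trimethylsilane
Product: 6 6-[(2Z)-3-(trimethylsilyl)prop-2-en-1-yl]carvone (major epimer: chain trans to the C5 isopropenyl group), via carvone lithium enolate 5 (not isolated)
Conditions: LiN(iPr)2 (LDA), THF, −78 °C; then 3, −78 → 0 °C
Reagents that add atoms: bromide 3, C[Si](C)(C)/C=C\CBr
Why: Kinetic deprotonation of carvone occurs at the α'-methylene C6 and SN2 alkylation of this cross-conjugated enolate by the allylic bromide attaches the three-carbon chain (enolate alkylation); the new C6 centre is planarised again in step 4, so its configuration is immaterial.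

Step 4
Reactants: 6 6-[(2Z)-3-(trimethylsilyl)prop-2-en-1-yl]carvone
Product: 8 6-methyl-6-[(2Z)-3-(trimethylsilyl)prop-2-en-1-yl]carvone (6-methyl trans and silylallyl chain cis to the C5 isopropenyl group), via tetrasubstituted lithium enolate 7 (not isolated)
Conditions: LiN(iPr)2 (LDA), THF, −78 °C; then MeI, DMPU, −78 → −20 °C
Reagents that add atoms: iodomethane, CI
Why: A second kinetic enolisation at C6 followed by enolate methylation creates the quaternary centre, iodomethane approaching the face opposite the adjacent pseudoaxial C5 isopropenyl group, so that the methyl ends up trans to isopropenyl (cis to H5) as the cis ring fusion requires.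

Step 5
Reactants: 8 6-methyl-6-[(2Z)-3-(trimethylsilyl)prop-2-en-1-yl]carvone
Product: 9 cis-fused 11-nordrima-2,7-dien-9-one (H5 and 10-CH3 both β)
Conditions: CF3CO2H, CH2Cl2, 0 °C → rt
Reagents that add atoms: none
Why: Markovnikov protonation of the isopropenyl group gives a tertiary cation at C4 that the Z-vinylsilane captures at its silicon-bearing carbon C3, and the β-silyl cation then loses silicon to leave C2=C3 (vinylsilane-terminated cation–olefin cyclisation by ipso substitution); no stereocentre is formed, the cis fusion being fixed by the centres set in steps 3 and 4.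

Step 6
Reactants: 9 cis-fused 11-nordrima-2,7-dien-9-one
Product: 10 cis-fused 11-nordrim-7-en-9-one
Conditions: H2 (1 atm), RhCl(PPh3)3 (cat.), toluene–EtOH, rt
Reagents that add atoms: none
Why: Homogeneous hydrogenation with this rhodium catalyst discriminates by alkene substitution and should saturate the cis-disubstituted C2=C3 bond while leaving the trisubstituted conjugated C7=C8 enone alone, the same selectivity that lets it reduce an isopropenyl group beside a conjugated enone.

Step 7
Reactants: 10 cis-fused 11-nordrim-7-en-9-one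
Product: 11 cis-fused 11-nordrima-6,8-dien-9-yl trifluoromethanesulfonate
Conditions: Tf2O, 2,6-di-tert-butyl-4-methylpyridine, CH2Cl2, 0 °C → rt
Reagents that add atoms: trifluoromethanesulfonic anhydride, O=S(=O)(OS(=O)(=O)C(F)(F)F)C(F)(F)F
Why: O-Triflylation of the enone carbonyl gives a triflyloxy-allyl cation from which the hindered base can only remove a C6 proton, because C10 is quaternary, giving the linear 9-triflyloxy-6,8-diene (dienyl triflate formation from an enone, as used for steroidal 3,5-dienyl triflates).

Step 8
Reactants: 11 cis-fused 11-nordrima-6,8-dien-9-yl trifluoromethanesulfonate; 12 2-(trimethylsilyl)ethanol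
Product: 13 2-(trimethylsilyl)ethyl cis-fused drima-6,8-dien-11-oate
Conditions: Pd(OAc)2 (cat.), PPh3 (cat.), CO (1 atm), Et3N, 12 (excess), DMF, 60 °C
Reagents that add atoms: carbon monoxide, [C-]#[O+]; alcohol 12, C[Si](C)(C)CCO
Why: Oxidative addition of the dienyl triflate to the zerovalent palladium formed in situ, CO insertion and alcoholysis of the acyl–palladium species by the primary alcohol give the dienoate (palladium-catalysed alkoxycarbonylation of an enol triflate), installing C11 as an ester that fluoride can later remove without attack at this hindered carbonyl.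

Step 9
Reactants: 13 2-(trimethylsilyl)ethyl cis-fused drima-6,8-dien-11-oate
Product: 14 2-(trimethylsilyl)ethyl 6β,9β-epidioxydrim-7-en-11-oate (cis-fused)
Conditions: O2, tetraphenylporphyrin (cat.), visible light, CH2Cl2, −20 °C
Reagents that add atoms: dioxygen, O=O
Why: Energy transfer from the excited porphyrin gives singlet oxygen, which should add in a concerted, suprafacial [4+2] (hetero-Diels–Alder) fashion to the s-cis-locked C6=C7–C8=C9 diene, forming O–C6 and O–C9 while the double bond moves to C7=C8. The closest known reaction type is the photooxygenation of cyclohexa-1,3-dienes and conjugated dienoates to 2,3-dioxabicyclo[2.2.2]oct-5-enes. The single new ring, the six-membered 1,2-dioxine ring O–C6–C7=C8–C9–O, closes by cycloaddition at both termini at once and leaves ring B bridged by the peroxide. C6 and C9 are created together: suprafacial addition forces both oxygens onto one face, and that face should be β because cis-fused ring A (C1 and the gem-dimethyl-bearing C4) is folded under the α-face, whereas the β-face carries only H5 and the C10 methyl. The step needs periselectivity ([4+2] over ene reaction at C12–H or C5–H) and β-facial selectivity; the rigid cisoid diene, the ester twisted out of conjugation by C12 and C10, and the concave shape of the cis-decalin are the substrate features expected to secure them.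

Step 10
Reactants: 14 2-(trimethylsilyl)ethyl 6β,9β-epidioxydrim-7-en-11-oate
Product: 15 2-(trimethylsilyl)ethyl 6β,9β-dihydroxydrim-7-en-11-oate
Conditions: Zn dust, AcOH, CH2Cl2, 0 °C → rt
Reagents that add atoms: none
Why: Zinc in acetic acid reduces the weak O–O bond by electron transfer and protonation (reductive cleavage of an endoperoxide) without breaking either C–O bond, so the secondary 6β- and tertiary 9β-hydroxyls appear with the configuration fixed in step 9.

Step 11
Reactants: 15 2-(trimethylsilyl)ethyl 6β,9β-dihydroxydrim-7-en-11-oate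
Product: 16 2-(trimethylsilyl)ethyl 6β,9β-dihydroxy-12-oxodrim-7-en-11-oate
Conditions: SeO2, 1,4-dioxane, 80 °C
Reagents that add atoms: selenium dioxide, O=[Se]=O
Why: Selenium dioxide attacks the trisubstituted C7=C8 bond in an ene reaction that takes hydrogen from the allylic group on the more substituted carbon C8, which can only be the C12 methyl because C9 is fully substituted, and [2,3]-sigmatropic shift with further oxidation gives the enal (Riley allylic oxidation) without touching a stereocentre.

Step 12
Reactants: 16 2-(trimethylsilyl)ethyl 6β,9β-dihydroxy-12-oxodrim-7-en-11-oate; 17 (2E,4E,6E)-octa-2,4,6-trienoic acid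
Product: 18 2-(trimethylsilyl)ethyl 9β-hydroxy-6β-[(2E,4E,6E)-octa-2,4,6-trienoyloxy]-12-oxodrim-7-en-11-oate
Conditions: DCC, DMAP (cat.), CH2Cl2, 0 °C → rt
Reagents that add atoms: acid 17, C/C=C/C=C/C=C/C(=O)O
Why: Carbodiimide activation with DMAP catalysis (Steglich esterification) acylates the secondary allylic 6-hydroxyl, which lies trans to C4 on the open β-face, whereas the tertiary 9-hydroxyl flanked by quaternary C10 and the ester cannot compete; the C6–O bond is not broken, so configuration is retained.

Step 13
Reactants: 18 2-(trimethylsilyl)ethyl 9β-hydroxy-6β-[(2E,4E,6E)-octa-2,4,6-trienoyloxy]-12-oxodrim-7-en-11-oate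
Product: 19 9β-hydroxy-6β-[(2E,4E,6E)-octa-2,4,6-trienoyloxy]-12-oxodrim-7-en-11-oic acid (cis-fused; target)
Conditions: Bu4NF (TBAF), THF, 0 °C; then aq. HCl to pH 3
Reagents that add atoms: none
Why: Fluoride attacks silicon and triggers β-elimination of ethene (fluoride-induced fragmentation of a 2-(trimethylsilyl)ethyl ester), releasing the hindered tertiary carboxylate without nucleophilic attack on any carbonyl, so the trienoate, the enal and all four stereocentres remain intact.

**Compound list**

1 | 3-(trimethylsilyl)prop-2-yn-1-ol | C[Si](C)(C)C#CCO | starting material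
2 | (Z)-3-(trimethylsilyl)prop-2-en-1-ol | C[Si](C)(C)/C=C\CO | intermediate
3 | (Z)-(3-bromoprop-1-en-1-yl)trimethylsilane | C[Si](C)(C)/C=C\CBr | intermediate
4 | (S)-carvone | CC1=CC[C@@H](CC1=O)C(C)=C | starting material
5 | lithium enolate of (S)-carvone (C1=C6 enolate) | [Li]OC1=C[C@@H](C(C)=C)CC=C1C | intermediate (not isolated)
6 | 2-methyl-5-(prop-1-en-2-yl)-6-[(2Z)-3-(trimethylsilyl)prop-2-en-1-yl]cyclohex-2-en-1-one, 5,6-trans major epimer, C5 as in (S)-carvone | C1C=C(C)C(=O)[C@H](C/C=C\[Si](C)(C)C)[C@H]1C(C)=C | intermediate
7 | lithium enolate of 6 (tetrasubstituted C1=C6 enolate) | [Li]OC1=C(C/C=C\[Si](C)(C)C)[C@@H](C(C)=C)CC=C1C | intermediate (not isolated)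
8 | 2,6-dimethyl-5-(prop-1-en-2-yl)-6-[(2Z)-3-(trimethylsilyl)prop-2-en-1-yl]cyclohex-2-en-1-one, 6-methyl trans to the C5 isopropenyl group | C1C=C(C)C(=O)[C@@](C)(C/C=C\[Si](C)(C)C)[C@H]1C(C)=C | intermediate
9 | cis-fused 11-nordrima-2,7-dien-9-one (H5 and 10-CH3 β) | C1C=C(C)C(=O)[C@@]2(C)CC=CC(C)(C)[C@@H]12 | intermediate
10 | cis-fused 11-nordrim-7-en-9-one | C1C=C(C)C(=O)[C@@]2(C)CCCC(C)(C)[C@@H]12 | intermediate
11 | cis-fused 11-nordrima-6,8-dien-9-yl trifluoromethanesulfonate | C1=CC(C)=C(OS(=O)(=O)C(F)(F)F)[C@@]2(C)CCCC(C)(C)[C@@H]12 | intermediate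
12 | 2-(trimethylsilyl)ethanol | C[Si](C)(C)CCO | starting material
13 | 2-(trimethylsilyl)ethyl cis-fused drima-6,8-dien-11-oate | C1=CC(C)=C(C(=O)OCC[Si](C)(C)C)[C@@]2(C)CCCC(C)(C)[C@@H]12 | intermediate (key-step precursor)
14 | 2-(trimethylsilyl)ethyl 6β,9β-epidioxydrim-7-en-11-oate | O3[C@@H]1C=C(C)[C@@](O3)(C(=O)OCC[Si](C)(C)C)[C@@]2(C)CCCC(C)(C)[C@@H]12 | intermediate (key-step product)
15 | 2-(trimethylsilyl)ethyl 6β,9β-dihydroxydrim-7-en-11-oate | O[C@@H]1C=C(C)[C@@](O)(C(=O)OCC[Si](C)(C)C)[C@@]2(C)CCCC(C)(C)[C@@H]12 | intermediate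
16 | 2-(trimethylsilyl)ethyl 6β,9β-dihydroxy-12-oxodrim-7-en-11-oate | O[C@@H]1C=C(C=O)[C@@](O)(C(=O)OCC[Si](C)(C)C)[C@@]2(C)CCCC(C)(C)[C@@H]12 | intermediate
17 | (2E,4E,6E)-octa-2,4,6-trienoic acid | C/C=C/C=C/C=C/C(=O)O | starting material
18 | 2-(trimethylsilyl)ethyl 9β-hydroxy-6β-[(2E,4E,6E)-octa-2,4,6-trienoyloxy]-12-oxodrim-7-en-11-oate | C/C=C/C=C/C=C/C(=O)O[C@@H]1C=C(C=O)[C@@](O)(C(=O)OCC[Si](C)(C)C)[C@@]2(C)CCCC(C)(C)[C@@H]12 | intermediate
19 | 9β-hydroxy-6β-[(2E,4E,6E)-octa-2,4,6-trienoyloxy]-12-oxodrim-7-en-11-oic acid, cis-fused | C/C=C/C=C/C=C/C(=O)O[C@@H]1C=C(C=O)[C@@](O)(C(=O)O)[C@@]2(C)CCCC(C)(C)[C@@H]12 | target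

Total step count: 13. Longest linear sequence: 13 steps (1 → 19); 11 steps from (S)-carvone 4.

**Steps most likely to fail**

Step 5. Cation formation by reversible protonation may be diverted before C3 closes onto C4, through proton loss to the isopropylidene isomer, hydride shift from C5 or protodesilylation of the vinylsilane. The fallback sets out from 8 and returns at 9. Markovnikov hydrochlorination of the isopropenyl group (dry HCl, CH2Cl2, −30 °C) should give the tertiary chloride F1. TiCl4 in CH2Cl2 at −78 °C then ionises the C–Cl bond under aprotic conditions, and ipso capture of the cation by the vinylsilane with loss of chlorotrimethylsilane should deliver 9.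

Step 9. The ester-bearing, fully substituted C9 terminus may slow the cycloaddition enough for ene-type oxygenation (at C12–H or C5–H) or attack from the α-face to compete. The fallback sets out from 13 and returns at 15, running the cycloaddition on an electron-rich diene and restoring the ester afterwards.
- iBu2AlH (DIBAL-H) in CH2Cl2 at −78 °C reduces the ester to cis-fused drima-6,8-dien-11-ol F2.
- Photooxygenation (O2, tetraphenylporphyrin, light, CH2Cl2) should give the 6β,9β-epidioxy carbinol F3 under the same facial bias.
- Zn/AcOH cleaves the O–O bond to drim-7-ene-6β,9β,11-triol F4.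
- The primary carbinol is oxidised selectively (TEMPO cat., NaOCl cat., NaClO2, MeCN/pH 6.7 phosphate buffer) to 6β,9β-dihydroxydrim-7-en-11-oic acid F5.
- O-Alkylation of the carboxyl group with O-[2-(trimethylsilyl)ethyl]-N,N'-diisopropylisourea in THF gives 15.

The acid level is reached only after the peroxide is reduced, because an α-peroxy carboxylate would be prone to decarboxylative fragmentation.

Step 11. The two allylic C–O bonds slow the ene step, and at the temperature then needed the free allylic C6 carbinol may be oxidised or tied up as a selenite ester. The fallback sets out from 14 (replacing steps 10 and 11) and returns at 16, using the peroxide bridge to mask both carbinol oxygens, since the bridgehead C6–H cannot enter an ene reaction. SeO2 (cat.) with t-BuOOH in CH2Cl2 at rt should hydroxylate C12 to the 12-hydroxy endoperoxide F6. MnO2 in CH2Cl2 oxidises it to the 12-oxo endoperoxide F7, and thiourea in MeOH then reduces the O–O bond to give 16.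

**Further compounds**

F1 | step 5 | 5-(2-chloropropan-2-yl)-2,6-dimethyl-6-[(2Z)-3-(trimethylsilyl)prop-2-en-1-yl]cyclohex-2-en-1-one (6-methyl trans to the C5 substituent) | C1C=C(C)C(=O)[C@@](C)(C/C=C\[Si](C)(C)C)[C@H]1C(C)(C)Cl
F2 | step 9 | cis-fused drima-6,8-dien-11-ol | C1=CC(C)=C(CO)[C@@]2(C)CCCC(C)(C)[C@@H]12
F3 | step 9 | 6β,9β-epidioxydrim-7-en-11-ol | O3[C@@H]1C=C(C)[C@@](O3)(CO)[C@@]2(C)CCCC(C)(C)[C@@H]12
F4 | step 9 | drim-7-ene-6β,9β,11-triol | O[C@@H]1C=C(C)[C@@](O)(CO)[C@@]2(C)CCCC(C)(C)[C@@H]12
F5 | step 9 | 6β,9β-dihydroxydrim-7-en-11-oic acid | O[C@@H]1C=C(C)[C@@](O)(C(=O)O)[C@@]2(C)CCCC(C)(C)[C@@H]12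
F6 | step 11 | 2-(trimethylsilyl)ethyl 6β,9β-epidioxy-12-hydroxydrim-7-en-11-oate | O3[C@@H]1C=C(CO)[C@@](O3)(C(=O)OCC[Si](C)(C)C)[C@@]2(C)CCCC(C)(C)[C@@H]12
F7 | step 11 | 2-(trimethylsilyl)ethyl 6β,9β-epidioxy-12-oxodrim-7-en-11-oate | O3[C@@H]1C=C(C=O)[C@@](O3)(C(=O)OCC[Si](C)(C)C)[C@@]2(C)CCCC(C)(C)[C@@H]12
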